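**Plan**

- Retrosynthesis: the six silyl ethers are cut first, then the C4–Cα bond of the styryl arm (Mizoroki–Heck), then O1–C2 of the dihydrofuran (key step), then the C2=C3 alkene of the open triarylethylene (benzylic Grignard addition and dehydration), and last the aryl–C(=O) bond of a 2-hydroxybenzophenone.
- Forward: ring A (the benzo ring) and ring C (the resorcinol ring on C3) are joined at the future C3 as a benzophenone; ring B (the catechol ring) arrives together with C2; the dihydrofuran ring is then closed through O1–C2; ring D (the hydroxystyryl arm) is attached at C4 last.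
- Enabling feature: C2 is benzylic and para to the C4' hydroxyl of ring B, so the C2=C3 alkene of the open form is a para-hydroxystilbene whose quinone methide tautomer has its methide carbon at C2, five atoms from O1 of ring A.
- Stereochemistry: C3 comes from catalyst-controlled proton delivery by a chiral phosphoric acid; C2 comes from ring closure anti to the C3 aryl group (trans); the E alkene comes from the Heck step.
- Protecting groups: fluoride-labile silyl ethers carry the phenols to the end, because the finished O1–C2 bond is a para-oxygenated benzylic aryl ether that would not survive a Lewis-acid dealkylation.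

Key step: step 11

Remark: the triarylethylene is carried as its Z isomer (ring A cis to ring B), the geometry expected from an equilibrating dehydration; both geometries lead to the same quinone methide once C3 is protonated.

Remark: which antipode of the phosphoric acid leads to the (2S,3S) series cannot be predicted with certainty; the enantiomer of TRIP is to be chosen, from the outcome of a first run, so that this series is formed.

Abbreviations: TBS = tert-butyldimethylsilyl; TRIP = 3,3'-bis(2,4,6-triisopropylphenyl)-1,1'-binaphthyl-2,2'-diyl hydrogen phosphate.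

**Route**

Step 1
Reactants: 1 1-bromo-3,5-dimethoxybenzene
Product: 3 2-bromo-4,6-dimethoxybenzaldehyde, via aryl iminium salt 2 (not isolated)
Conditions: POCl3 (2 equiv), DMF, 0 °C → 100 °C; then ice-water
Reagents that add atoms: N,N-dimethylformamide CN(C)C=O; water O
Why: Vilsmeier–Haack formylation, in which the chloroiminium electrophile made from POCl3 and DMF attacks C2 of 1 (para to one methoxy group and ortho to the other) in preference to the more crowded carbon between the two methoxy groups, and water hydrolyses iminium salt 2 to the aldehyde.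

Step 2
Reactants: 1 1-bromo-3,5-dimethoxybenzene; 3 2-bromo-4,6-dimethoxybenzaldehyde
Product: 5 (2-bromo-4,6-dimethoxyphenyl)(3,5-dimethoxyphenyl)methanol (racemic), via 3,5-dimethoxyphenylmagnesium bromide 4 (not isolated)
Conditions: 1, Mg, I2 (cat.), THF, 50 °C; then 3, THF, 0 °C → rt; aq NH4Cl
Reagents that add atoms: none
Why: Grignard addition of an aryl nucleophile to an aldehyde, which should be much faster than any exchange of 4 with the hindered aryl bromide of 3, so the bromine that later carries the styryl arm is kept.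

Step 3
Reactants: 5 (2-bromo-4,6-dimethoxyphenyl)(3,5-dimethoxyphenyl)methanol
Product: 6 (2-bromo-4,6-dimethoxyphenyl)(3,5-dimethoxyphenyl)methanone
Conditions: Dess–Martin periodinane (1.3 equiv), CH2Cl2, rt
Reagents that add atoms: none
Why: Dess–Martin oxidation of a secondary diaryl carbinol to the benzophenone under neutral conditions that leave the aryl bromide and the methyl ethers alone, the racemic carbinol centre being removed in the process.

Step 4
Reactants: 6 (2-bromo-4,6-dimethoxyphenyl)(3,5-dimethoxyphenyl)methanone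
Product: 7 (2-bromo-4,6-dihydroxyphenyl)(3,5-dihydroxyphenyl)methanone
Conditions: BBr3 (8 equiv), CH2Cl2, −78 °C → rt; then H2O
Reagents that add atoms: none
Why: Lewis-acid cleavage of aryl methyl ethers with BBr3, placed at the robust benzophenone stage because the later O1–C2 bond is itself a benzylic aryl ether that such a reagent would open, so that all four phenols can be re-protected as fluoride-labile silyl ethers.

Step 5
Reactants: 7 (2-bromo-4,6-dihydroxyphenyl)(3,5-dihydroxyphenyl)methanone
Product: 8 {2-bromo-6-hydroxy-4-[(TBS)oxy]phenyl}{3,5-bis[(TBS)oxy]phenyl}methanone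
Conditions: TBSCl (3.1 equiv), imidazole (6.2 equiv), DMF, 0 °C → rt
Reagents that add atoms: tert-butyldimethylsilyl chloride CC(C)(C)[Si](C)(C)Cl
Why: Selective silylation of phenols, in which the three unhindered hydroxyls should react while the hydroxyl ortho to the carbonyl group, held in an intramolecular hydrogen bond and shielded by the diaryl ketone, stays free and later becomes O1.

Step 6
Reactants: 9 3,4-dihydroxybenzaldehyde
Product: 10 3,4-bis(prop-2-en-1-yloxy)benzaldehyde
Conditions: allyl bromide (2.4 equiv), K2CO3 (3 equiv), DMF, 50 °C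
Reagents that add atoms: allyl bromide C=CCBr
Why: Williamson ether synthesis on both catechol oxygens, allyl being chosen because it survives Grignard chemistry and mild acid and can later be removed without acid or fluoride.

Step 7
Reactants: 10 3,4-bis(prop-2-en-1-yloxy)benzaldehyde
Product: 11 [3,4-bis(prop-2-en-1-yloxy)phenyl]methanol
Conditions: NaBH4, MeOH, 0 °C
Reagents that add atoms: none
Why: Hydride reduction of an aromatic aldehyde with NaBH4, which touches neither the allyl ethers nor the ring.

Step 8
Reactants: 11 [3,4-bis(prop-2-en-1-yloxy)phenyl]methanol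
Product: 12 4-(chloromethyl)-1,2-bis(prop-2-en-1-yloxy)benzene
Conditions: SOCl2 (1.2 equiv), CH2Cl2, 0 °C → rt; evaporated and used crude
Reagents that add atoms: thionyl chloride ClS(Cl)=O
Why: Chlorination of an electron-rich benzylic alcohol through its chlorosulfite, the volatile by-products allowing the sensitive chloride to be taken on without purification.

Step 9
Reactants: 12 4-(chloromethyl)-1,2-bis(prop-2-en-1-yloxy)benzene; 8 {2-bromo-6-hydroxy-4-[(TBS)oxy]phenyl}{3,5-bis[(TBS)oxy]phenyl}methanone
Product: 15 3-bromo-2-{(Z)-2-[3,4-bis(prop-2-en-1-yloxy)phenyl]-1-{3,5-bis[(TBS)oxy]phenyl}ethenyl}-5-[(TBS)oxy]phenol, via benzylic Grignard reagent 13 (not isolated), via tertiary carbinol 14 (not isolated)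
Conditions: 12, Mg (excess), 2-MeTHF, 0 °C, slow addition; then 8 (0.4 equiv), THF, 0 °C → rt; aq NH4Cl; then PPTS (10 mol %), toluene, 60 °C
Reagents that add atoms: none
Why: Grignard addition to a diaryl ketone followed by acid-catalysed E1 dehydration, in which one equivalent of 13 deprotonates the phenol of 8, a second adds to the carbonyl group, and carbinol 14 loses water through a cation stabilised by ring A to give the triarylethylene, expected to settle as the Z isomer because the twisted, doubly ortho-substituted ring A is best placed cis to ring B while rings B and C form a planar trans-stilbene unit.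

Step 10
Reactants: 15 3-bromo-2-{(Z)-2-[3,4-bis(prop-2-en-1-yloxy)phenyl]-1-{3,5-bis[(TBS)oxy]phenyl}ethenyl}-5-[(TBS)oxy]phenol
Product: 16 4-[(Z)-2-{2-bromo-6-hydroxy-4-[(TBS)oxy]phenyl}-2-{3,5-bis[(TBS)oxy]phenyl}ethenyl]benzene-1,2-diol
Conditions: Pd(PPh3)4 (5 mol %), morpholine (10 equiv), THF, rt, argon
Reagents that add atoms: none
Why: Tsuji–Trost deallylation, in which zerovalent palladium ionises both aryl allyl ethers to π-allyl complexes that morpholine captures at room temperature, where the hindered aryl bromide should not undergo oxidative addition, the silyl ethers are stable, and no acid is present that could cyclise the freed para-hydroxystilbene before the chiral catalyst is added.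

Step 11
Reactants: 16 4-[(Z)-2-{2-bromo-6-hydroxy-4-[(TBS)oxy]phenyl}-2-{3,5-bis[(TBS)oxy]phenyl}ethenyl]benzene-1,2-diol
Product: 18 4-[(2S,3S)-4-bromo-3-{3,5-bis[(TBS)oxy]phenyl}-6-[(TBS)oxy]-2,3-dihydro-1-benzofuran-2-yl]benzene-1,2-diol, via para-quinone methide 17 (not isolated)
Conditions: TRIP (10 mol %, the enantiomer that gives the 2S,3S dihydrobenzofuran), 5 Å molecular sieves, toluene (0.02 M), 0 °C, argon; then filtration through NaHCO3/silica
Reagents that add atoms: none
Why: Proposed new method: the phosphoric acid is expected to act as a proton shuttle, its P=O oxygen taking the C4' hydroxyl proton of ring B while its P–OH delivers a proton to C3, which gives para-quinone methide 17 hydrogen-bonded to the chiral acid, and the ring A hydroxyl O1 then adds to the methide carbon C2 in an oxa-1,6-addition that re-aromatises ring B and forms O1–C2, so that the overall change is a redox-neutral isomerisation. The closest known reaction types are the activation of para-hydroxystyrenes as para-quinone methides by chiral phosphoric acids for asymmetric 1,6-additions and the acid-catalysed cyclisation of 2-hydroxystilbenes to 2-aryl-2,3-dihydrobenzofurans, the new element being that the proton transfer itself creates a stereocentre. The dihydrofuran ring closes in the 5-exo-trig mode, O1 attacking the exocyclic methide carbon. C3 is set by face-selective proton delivery inside the hydrogen-bonded complex (catalyst control), and C2 by closure anti to the C3 aryl group, trans also being the thermodynamic outcome because the O1–C2 bond can reopen without touching C3. The step needs productive protonation at C3 and not at C2, and this is secured because protonation at C2 gives a cation on the ring A side that has no nucleophile within reach and simply reverts, because neither ring C nor the meta C3' hydroxyl can form a quinone methide, and because the weakly donating C6 silyl ether and the twist imposed on ring A by its two ortho substituents keep that unproductive cation from being overly favoured. The reaction is to be stopped at full conversion and the acid removed at once, since reversal through 17 would erode C3.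

Step 12
Reactants: 18 4-[(2S,3S)-4-bromo-3-{3,5-bis[(TBS)oxy]phenyl}-6-[(TBS)oxy]-2,3-dihydro-1-benzofuran-2-yl]benzene-1,2-diol
Product: 19 (2S,3S)-4-bromo-2-{3,4-bis[(TBS)oxy]phenyl}-3-{3,5-bis[(TBS)oxy]phenyl}-6-[(TBS)oxy]-2,3-dihydro-1-benzofuran
Conditions: TBSCl (2.5 equiv), imidazole (5 equiv), DMF, 0 °C → rt
Reagents that add atoms: tert-butyldimethylsilyl chloride CC(C)(C)[Si](C)(C)Cl
Why: Silylation of the catechol with TBSCl and imidazole, which caps the C4' hydroxyl and thereby closes the only path back to a quinone methide, so that both stereocentres are locked before the basic, hot Heck step.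

Step 13
Reactants: 19 (2S,3S)-4-bromo-2-{3,4-bis[(TBS)oxy]phenyl}-3-{3,5-bis[(TBS)oxy]phenyl}-6-[(TBS)oxy]-2,3-dihydro-1-benzofuran; 20 tert-butyl(4-ethenylphenoxy)dimethylsilane
Product: 21 hexakis-O-TBS scirpusin A, that is (2S,3S)-2-{3,4-bis[(TBS)oxy]phenyl}-3-{3,5-bis[(TBS)oxy]phenyl}-6-[(TBS)oxy]-4-[(E)-2-{4-[(TBS)oxy]phenyl}ethenyl]-2,3-dihydro-1-benzofuran
Conditions: Pd(P(t-Bu)3)2 (5 mol %), Cy2NMe (1.5 equiv), 1,4-dioxane, 80 °C
Reagents that add atoms: none
Why: Mizoroki–Heck reaction, in which the bulky electron-rich phosphine allows oxidative addition of the ortho-substituted aryl bromide, syn insertion at the terminal carbon of the styrene and syn β-hydride elimination give the E-stilbene, and the tertiary amine base leaves the aryl silyl ethers and both stereocentres untouched.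

Step 14
Reactants: 21 hexakis-O-TBS scirpusin A
Product: 22 scirpusin A
Conditions: TBAF (7 equiv), AcOH (7 equiv), THF, 0 °C → rt, argon
Reagents that add atoms: none
Why: Fluoride-mediated cleavage of all six aryl silyl ethers, buffered with acetic acid so that no Lewis acid (which would open O1–C2), no strong protic acid (which would protonate the hydroxystilbene) and no free phenoxide (which could reopen the ring through the quinone methide) is present.

**Compound list**

1 | 1-bromo-3,5-dimethoxybenzene | COc1cc(Br)cc(OC)c1 | starting material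
2 | N-[(2-bromo-4,6-dimethoxyphenyl)methylidene]-N-methylmethanaminium dichlorophosphate | COc1cc(Br)c(C=[N+](C)C)c(OC)c1.[O-]P(=O)(Cl)Cl | intermediate (not isolated)
3 | 2-bromo-4,6-dimethoxybenzaldehyde | COc1cc(Br)c(C=O)c(OC)c1 | intermediate
4 | 3,5-dimethoxyphenylmagnesium bromide | COc1cc(OC)cc([Mg]Br)c1 | intermediate (not isolated)
5 | (2-bromo-4,6-dimethoxyphenyl)(3,5-dimethoxyphenyl)methanol, racemic | COc1cc(OC)cc(C(O)c2c(Br)cc(OC)cc2OC)c1 | intermediate
6 | (2-bromo-4,6-dimethoxyphenyl)(3,5-dimethoxyphenyl)methanone | COc1cc(OC)cc(C(=O)c2c(Br)cc(OC)cc2OC)c1 | intermediate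
7 | (2-bromo-4,6-dihydroxyphenyl)(3,5-dihydroxyphenyl)methanone | Oc1cc(O)cc(C(=O)c2c(Br)cc(O)cc2O)c1 | intermediate
8 | {2-bromo-6-hydroxy-4-[(TBS)oxy]phenyl}{3,5-bis[(TBS)oxy]phenyl}methanone | CC(C)(C)[Si](C)(C)Oc1cc(O[Si](C)(C)C(C)(C)C)cc(C(=O)c2c(Br)cc(O[Si](C)(C)C(C)(C)C)cc2O)c1 | intermediate
9 | 3,4-dihydroxybenzaldehyde | O=Cc1ccc(O)c(O)c1 | starting material
10 | 3,4-bis(prop-2-en-1-yloxy)benzaldehyde | C=CCOc1ccc(C=O)cc1OCC=C | intermediate
11 | [3,4-bis(prop-2-en-1-yloxy)phenyl]methanol | C=CCOc1ccc(CO)cc1OCC=C | intermediate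
12 | 4-(chloromethyl)-1,2-bis(prop-2-en-1-yloxy)benzene | C=CCOc1ccc(CCl)cc1OCC=C | intermediate
13 | [3,4-bis(prop-2-en-1-yloxy)benzyl]magnesium chloride | C=CCOc1ccc(C[Mg]Cl)cc1OCC=C | intermediate (not isolated)
14 | 3-bromo-2-{2-[3,4-bis(prop-2-en-1-yloxy)phenyl]-1-{3,5-bis[(TBS)oxy]phenyl}-1-hydroxyethyl}-5-[(TBS)oxy]phenol, racemic | Oc1cc(O[Si](C)(C)C(C)(C)C)cc(Br)c1C(O)(Cc1ccc(OCC=C)c(OCC=C)c1)c1cc(O[Si](C)(C)C(C)(C)C)cc(O[Si](C)(C)C(C)(C)C)c1 | intermediate (not isolated)
15 | 3-bromo-2-{(Z)-2-[3,4-bis(prop-2-en-1-yloxy)phenyl]-1-{3,5-bis[(TBS)oxy]phenyl}ethenyl}-5-[(TBS)oxy]phenol | Oc1cc(O[Si](C)(C)C(C)(C)C)cc(Br)c1/C(c1cc(O[Si](C)(C)C(C)(C)C)cc(O[Si](C)(C)C(C)(C)C)c1)=C\c1ccc(OCC=C)c(OCC=C)c1 | intermediate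
16 | 4-[(Z)-2-{2-bromo-6-hydroxy-4-[(TBS)oxy]phenyl}-2-{3,5-bis[(TBS)oxy]phenyl}ethenyl]benzene-1,2-diol | Oc1cc(O[Si](C)(C)C(C)(C)C)cc(Br)c1/C(c1cc(O[Si](C)(C)C(C)(C)C)cc(O[Si](C)(C)C(C)(C)C)c1)=C\c1ccc(O)c(O)c1 | intermediate (precursor of the key step)
17 | 4-[(2S)-2-{2-bromo-6-hydroxy-4-[(TBS)oxy]phenyl}-2-{3,5-bis[(TBS)oxy]phenyl}ethylidene]-2-hydroxycyclohexa-2,5-dien-1-one | O=C1C=CC(=C[C@H](c2c(O)cc(O[Si](C)(C)C(C)(C)C)cc2Br)c2cc(O[Si](C)(C)C(C)(C)C)cc(O[Si](C)(C)C(C)(C)C)c2)C=C1O | intermediate (not isolated)
18 | 4-[(2S,3S)-4-bromo-3-{3,5-bis[(TBS)oxy]phenyl}-6-[(TBS)oxy]-2,3-dihydro-1-benzofuran-2-yl]benzene-1,2-diol | Brc1cc(O[Si](C)(C)C(C)(C)C)cc2c1[C@H](c1cc(O[Si](C)(C)C(C)(C)C)cc(O[Si](C)(C)C(C)(C)C)c1)[C@@H](c1ccc(O)c(O)c1)O2 | intermediate (product of the key step)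
19 | (2S,3S)-4-bromo-2-{3,4-bis[(TBS)oxy]phenyl}-3-{3,5-bis[(TBS)oxy]phenyl}-6-[(TBS)oxy]-2,3-dihydro-1-benzofuran | Brc1cc(O[Si](C)(C)C(C)(C)C)cc2c1[C@H](c1cc(O[Si](C)(C)C(C)(C)C)cc(O[Si](C)(C)C(C)(C)C)c1)[C@@H](c1ccc(O[Si](C)(C)C(C)(C)C)c(O[Si](C)(C)C(C)(C)C)c1)O2 | intermediate
20 | tert-butyl(4-ethenylphenoxy)dimethylsilane | C=Cc1ccc(O[Si](C)(C)C(C)(C)C)cc1 | starting material
21 | (2S,3S)-2-{3,4-bis[(TBS)oxy]phenyl}-3-{3,5-bis[(TBS)oxy]phenyl}-6-[(TBS)oxy]-4-[(E)-2-{4-[(TBS)oxy]phenyl}ethenyl]-2,3-dihydro-1-benzofuran | CC(C)(C)[Si](C)(C)Oc1ccc(/C=C/c2cc(O[Si](C)(C)C(C)(C)C)cc3c2[C@H](c2cc(O[Si](C)(C)C(C)(C)C)cc(O[Si](C)(C)C(C)(C)C)c2)[C@@H](c2ccc(O[Si](C)(C)C(C)(C)C)c(O[Si](C)(C)C(C)(C)C)c2)O3)cc1 | intermediate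
22 | scirpusin A, (2S,3S) | Oc1ccc(/C=C/c2cc(O)cc3c2[C@H](c2cc(O)cc(O)c2)[C@@H](c2ccc(O)c(O)c2)O3)cc1 | target

**Step count and risks**

Total step count: 14. Longest linear sequence: 11 steps (steps 1–5 and 9–14, from 1 to 22); the ring B branch (steps 6–8) joins at step 9.

Steps most likely to fail:

1. Step 11 (new method). Proton delivery to C3 may be too slow for an acid of this strength, so that reversible protonation at C2 and slow uncatalysed closure take over; the face selectivity of the proton transfer may be low; and the product may lose optical purity by reopening through the quinone methide. Fallback, from 16 back to 18: an achiral Brønsted acid (diphenyl phosphate, 10 mol %, toluene, rt) would run the same closure without enantiocontrol, which is the known acid-catalysed cyclisation of 2-hydroxystilbenes to trans-2-aryl-2,3-dihydrobenzofurans, and should give the racemic trans-dihydrobenzofuran F1. Preparative chromatography on a chiral stationary phase (supercritical CO2 with an alcohol modifier) would then separate 18 from its (2R,3R) mirror image F2, and the route resumes at 18.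

2. Step 9. Wurtz-type homocoupling may consume the electron-rich benzylic chloride while the Grignard reagent is formed, and addition to a ketone that is both doubly ortho-substituted and deactivated as its phenoxide may be sluggish. Fallback, from 8 back to 16 (steps 9 and 10 are bypassed): MeMgBr (3 equiv, THF, 0 °C → rt), a small nucleophile that adds readily to hindered 2-hydroxybenzophenones, should give the tertiary methyl carbinol F3, which PPTS in warm toluene dehydrates to the 1,1-diarylethene F4. A Mizoroki–Heck arylation of F4 with 4-iodobenzene-1,2-diyl diacetate (Pd(OAc)2, P(o-tol)3, Et3N, DMF, 80 °C; the aryl iodide should react well before the hindered ring A bromide) brings in ring B and gives the triarylethylene diacetate F5, which is equilibrated to its Z isomer with a trace of acid while both catechol oxygens are still acylated. Hydrazine hydrate in THF/MeOH at 0 °C then removes the two acetates without acid and without touching the silyl ethers, rejoining the route at 16.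

3. Step 13. Alkene insertion at the crowded arylpalladium bromide next to the C3 aryl group may be slow, so that hydrodebromination and catalyst decomposition win. Fallback, from 20 and 19 back to 21: cross-metathesis of 20 with vinylboronic acid pinacol ester (second-generation Grubbs catalyst, CH2Cl2, 40 °C) should give the (E)-styrylboronate F6. A Suzuki–Miyaura coupling of F6 with 19 (Pd(OAc)2, 2-dicyclohexylphosphino-2',6'-dimethoxybiphenyl, K3PO4, toluene/H2O, 70 °C) then forms the same C4–Cα bond with the alkene geometry fixed beforehand and returns to 21; any partial loss of a silyl group there is harmless, because step 14 removes them all.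

**Further compounds**

F1 | step 11 | racemic trans-4-[4-bromo-3-{3,5-bis[(TBS)oxy]phenyl}-6-[(TBS)oxy]-2,3-dihydro-1-benzofuran-2-yl]benzene-1,2-diol (1:1 mixture of the 2S,3S and 2R,3R forms) | Brc1cc(O[Si](C)(C)C(C)(C)C)cc2c1[C@H](c1cc(O[Si](C)(C)C(C)(C)C)cc(O[Si](C)(C)C(C)(C)C)c1)[C@@H](c1ccc(O)c(O)c1)O2.Brc1cc(O[Si](C)(C)C(C)(C)C)cc2c1[C@@H](c1cc(O[Si](C)(C)C(C)(C)C)cc(O[Si](C)(C)C(C)(C)C)c1)[C@H](c1ccc(O)c(O)c1)O2
F2 | step 11 | 4-[(2R,3R)-4-bromo-3-{3,5-bis[(TBS)oxy]phenyl}-6-[(TBS)oxy]-2,3-dihydro-1-benzofuran-2-yl]benzene-1,2-diol | Brc1cc(O[Si](C)(C)C(C)(C)C)cc2c1[C@@H](c1cc(O[Si](C)(C)C(C)(C)C)cc(O[Si](C)(C)C(C)(C)C)c1)[C@H](c1ccc(O)c(O)c1)O2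
F3 | step 9 | 3-bromo-2-{1-{3,5-bis[(TBS)oxy]phenyl}-1-hydroxyethyl}-5-[(TBS)oxy]phenol, racemic | CC(O)(c1cc(O[Si](C)(C)C(C)(C)C)cc(O[Si](C)(C)C(C)(C)C)c1)c1c(O)cc(O[Si](C)(C)C(C)(C)C)cc1Br
F4 | step 9 | 3-bromo-2-{1-{3,5-bis[(TBS)oxy]phenyl}ethenyl}-5-[(TBS)oxy]phenol | C=C(c1cc(O[Si](C)(C)C(C)(C)C)cc(O[Si](C)(C)C(C)(C)C)c1)c1c(O)cc(O[Si](C)(C)C(C)(C)C)cc1Br
F5 | step 9 | 4-[(Z)-2-{2-bromo-6-hydroxy-4-[(TBS)oxy]phenyl}-2-{3,5-bis[(TBS)oxy]phenyl}ethenyl]benzene-1,2-diyl diacetate | CC(=O)Oc1ccc(/C=C(/c2cc(O[Si](C)(C)C(C)(C)C)cc(O[Si](C)(C)C(C)(C)C)c2)c2c(O)cc(O[Si](C)(C)C(C)(C)C)cc2Br)cc1OC(C)=O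
F6 | step 13 | tert-butyldimethyl{4-[(E)-2-(4,4,5,5-tetramethyl-1,3,2-dioxaborolan-2-yl)ethenyl]phenoxy}silane | CC(C)(C)[Si](C)(C)Oc1ccc(/C=C/B2OC(C)(C)C(C)(C)O2)cc1
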